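**Plan**
1. Cuts, in order: (a) the methyl ether that masks the C2 hydroxyl, so that the ring becomes symmetric 2,5-dimethoxy-1,4-benzoquinone; (b) the bond between chain C1 and ring C3, read as a primary alkyl radical plus a quinone C–H, the radical coming from a C16 carboxylic acid by loss of CO2; (c) the C9=C10 alkene of that acid (Wittig).
2. Forward: the chain acid is built first (bromide, phosphonium salt, Z-selective Wittig, saponification), then joined to the ready-made quinone ring by silver/peroxodisulfate decarboxylative radical alkylation; no ring is built; the C2 hydroxyl is unveiled last by regioselective hydrolysis.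
3. Enabling feature: C3–H of the benzoquinone ring is an open sp2 carbon between the C4 carbonyl and the oxygen-bearing C2. A nucleophilic alkyl radical adds there to a ring radical stabilised by the C2 oxygen and the C1 carbonyl, and loss of one electron and H+ restores the quinone.
4. Helper: with both oxygens methylated, C3 and C6 are equivalent, so the coupling has no regiochemical choice; the chain alkenes (C8, C11) are too far from the radical carbon to cyclise.
5. Stereochemistry: no stereocentre; 11Z is bought with (Z)-hept-3-en-1-ol, 8Z comes from the lithium-free Wittig of a non-stabilised ylide, and both are carried through unchanged.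

Key step: step 5

Remark: (9Z,12Z)-hexadeca-9,12-dienoic acid is sold only as a lipid standard in milligram lots, so it is made here; ring atoms are numbered C1(=O), C2(OH), C3(chain), C4(=O), C5(OMe), C6(H).

**Step 1**
Reactants: 1 (Z)-hept-3-en-1-ol
Product: 2 (Z)-1-bromohept-3-ene
Conditions: CBr4, PPh3, CH2Cl2, 0 °C to rt
Reagents that add atoms: carbon tetrabromide, BrC(Br)(Br)Br
Why: Appel bromination, in which bromide displaces the activated oxygen by SN2 at the primary carbon under neutral conditions that leave the remote Z alkene untouched.

**Step 2**
Reactants: 2 (Z)-1-bromohept-3-ene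
Product: 3 [(3Z)-hept-3-en-1-yl]triphenylphosphonium bromide
Conditions: PPh3, MeCN, reflux
Reagents that add atoms: triphenylphosphine, c1ccc(cc1)P(c1ccccc1)c1ccccc1
Why: SN2 quaternisation of PPh3 by the unhindered primary bromide (phosphonium salt formation), a neutral process that cannot isomerise the Z alkene.

**Step 3**
Reactants: 3 [(3Z)-hept-3-en-1-yl]triphenylphosphonium bromide; 4 methyl 9-oxononanoate
Product: 6 methyl (9Z,12Z)-hexadeca-9,12-dienoate, via phosphonium ylide 5 (not isolated)
Conditions: NaN(SiMe3)2, THF, −78 °C; then 4, −78 °C to rt
Reagents that add atoms: none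
Why: Wittig olefination, in which the non-stabilised ylide made with a lithium-free base adds to the aldehyde through the kinetically favoured cis-oxaphosphetane and should set C9=C10 as Z, while the ester is too slow an electrophile to compete and the existing Z alkene is not touched.

**Step 4**
Reactants: 6 methyl (9Z,12Z)-hexadeca-9,12-dienoate
Product: 7 (9Z,12Z)-hexadeca-9,12-dienoic acid
Conditions: LiOH·H2O, THF/MeOH/H2O, rt; then 1 M HCl
Reagents that add atoms: lithium hydroxide, [Li+].[OH-]
Why: Ester saponification at room temperature, to which the skipped Z,Z-diene is inert because its bis-allylic hydrogens are far too weakly acidic for hydroxide.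

**Step 5**
Reactants: 7 (9Z,12Z)-hexadeca-9,12-dienoic acid; 8 2,5-dimethoxy-1,4-benzoquinone
Product: 9 2,5-dimethoxy-3-[(8Z,11Z)-pentadeca-8,11-dien-1-yl]-1,4-benzoquinone
Conditions: 8 (3 equiv), AgNO3 (0.3 equiv), MeCN/H2O (2:1), 65 °C, Ar, dark; slow addition of 7 and (NH4)2S2O8 (1.5 equiv)
Reagents that add atoms: none
Why: Divalent silver, formed from AgNO3 and peroxodisulfate, oxidises the carboxylate of 7 to an acyloxy radical that loses CO2 to the primary (8Z,11Z)-pentadeca-8,11-dienyl radical; this nucleophilic radical adds to the open ring carbon C3 of 8, giving a ring radical at C2 stabilised by the methoxy oxygen and the C1 carbonyl, and loss of one electron (to divalent silver or peroxodisulfate) and of the C3 proton restores the quinone. The closest known reaction type is the silver/peroxodisulfate decarboxylative alkylation of quinones (Jacobsen–Torssell reaction, Minisci-type), long used to place primary alkyl chains on C3 of 2-hydroxy- and 2-alkoxy-1,4-quinones. No ring is closed and no stereocentre is formed. Site selectivity is secured by the two methyl ethers, which make C3 and C6 equivalent and leave no other open position; mono-alkylation is favoured by the excess of 8 and by the greater hindrance and electron richness of 9. The two Z alkenes should survive because they sit at C8 and C11 of the radical, too far for five- or six-membered radical ring closure, and because slow addition under argon in the dark keeps the radical concentration low and the bis-allylic CH2 unattacked.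

**Step 6**
Reactants: 9 2,5-dimethoxy-3-[(8Z,11Z)-pentadeca-8,11-dien-1-yl]-1,4-benzoquinone
Product: 10 2-hydroxy-5-methoxy-3-[(8Z,11Z)-pentadeca-8,11-dien-1-yl]-1,4-benzoquinone (Sorgoleone-360)
Conditions: 70% aq HClO4, 1,4-dioxane, rt, dark
Reagents that add atoms: water, O
Why: Acid-catalysed hydrolysis of a vinylogous ester by addition–elimination; the C2 methoxy is pushed out of the ring plane by the C3 chain and the C1 carbonyl, is less stabilised by conjugation than the C5 methoxy and should therefore be the one replaced by water, as in the closely related perchloric acid demethylations of 3-alkyl-2,5-dimethoxy-1,4-benzoquinones, while the isolated Z alkenes are not protonated under these conditions.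

**Compound list**
1 | (Z)-hept-3-en-1-ol | CCC/C=C\CCO | starting material
2 | (Z)-1-bromohept-3-ene | CCC/C=C\CCBr | intermediate
3 | [(3Z)-hept-3-en-1-yl]triphenylphosphonium bromide | CCC/C=C\CC[P+](c1ccccc1)(c1ccccc1)c1ccccc1.[Br-] | intermediate
4 | methyl 9-oxononanoate | COC(=O)CCCCCCCC=O | starting material
5 | [(3Z)-hept-3-en-1-ylidene]triphenylphosphorane (ylide, not isolated) | CCC/C=C\CC=P(c1ccccc1)(c1ccccc1)c1ccccc1 | intermediate
6 | methyl (9Z,12Z)-hexadeca-9,12-dienoate | CCC/C=C\C/C=C\CCCCCCCC(=O)OC | intermediate
7 | (9Z,12Z)-hexadeca-9,12-dienoic acid | CCC/C=C\C/C=C\CCCCCCCC(=O)O | intermediate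
8 | 2,5-dimethoxy-1,4-benzoquinone | COC1=CC(=O)C(OC)=CC1=O | starting material
9 | 2,5-dimethoxy-3-[(8Z,11Z)-pentadeca-8,11-dien-1-yl]-1,4-benzoquinone | CCC/C=C\C/C=C\CCCCCCCC1=C(OC)C(=O)C=C(OC)C1=O | intermediate
10 | 2-hydroxy-5-methoxy-3-[(8Z,11Z)-pentadeca-8,11-dien-1-yl]-1,4-benzoquinone (Sorgoleone-360) | CCC/C=C\C/C=C\CCCCCCCC1=C(O)C(=O)C=C(OC)C1=O | target

**Count**
Total steps: 6. Longest linear sequence: 6 steps (1 → 2 → 3 → 6 → 7 → 9 → 10); 4 and 8 are purchased.

**Steps most likely to fail**

Step 5. The skipped diene may be attacked at its bis-allylic CH2 by sulfate radical anion or by the alkyl radical, with double-bond migration. Capture of the radical by the sparingly soluble, electron-rich quinone may be too slow, so that the radical is lost by reduction or oxidation. A second alkylation at C6 may also occur. The fallback replaces the radical coupling by an aryllithium alkylation that never exposes the diene to radicals or to organolithium; it sets out from 3 and comes back at 9. Commercial 1,2,4,5-tetramethoxybenzene is lithiated (n-BuLi, THF, 0 °C) and alkylated with commercial 9-bromonon-1-ene to 1,2,4,5-tetramethoxy-3-(non-8-en-1-yl)benzene F1. Oxidative cleavage of the terminal alkene (OsO4 cat., NaIO4, 2,6-lutidine, dioxane/H2O) gives 8-(2,3,5,6-tetramethoxyphenyl)octanal F2. Wittig reaction of F2 with ylide 5, made from 3 as in step 3, gives 1,2,4,5-tetramethoxy-3-[(8Z,11Z)-pentadeca-8,11-dien-1-yl]benzene F3. Oxidative demethylation of F3 with (NH4)2Ce(NO3)6 (MeCN/H2O, 0 °C) gives 9.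

Step 6. Hydrolysis may occur at the C5 methoxy or at both methoxy groups, and the strong acid may cause migration or hydration of the alkenes. The fallback replaces kinetic hydrolysis by full hydrolysis followed by equilibrating mono-etherification under mild acid; it sets out from 9 and comes back at 10. Both ether groups of 9 are hydrolysed (NaOH, THF/H2O, rt; then dilute HCl) to 2,5-dihydroxy-3-[(8Z,11Z)-pentadeca-8,11-dien-1-yl]-1,4-benzoquinone F4. F4 is then etherified in MeOH with catalytic H2SO4 at rt, where the unhindered C5 hydroxyl, whose methyl ether can stay coplanar with the ring, should be the one converted, giving 10.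

Step 3. The Z selectivity of the Wittig reaction may erode, giving an E isomer that is hard to separate, and the ylide may be quenched by enolisation of the aldehyde. The fallback sets both alkenes together by syn semi-hydrogenation of a skipped diyne; it sets out from 4 and comes back at 6. Aldehyde 4 is homologated with dimethyl (1-diazo-2-oxopropyl)phosphonate (K2CO3, MeOH; Ohira–Bestmann) to methyl dec-9-ynoate F5. Copper-mediated coupling of F5 with commercial 1-bromohex-2-yne (CuI, NaI, Cs2CO3, DMF, rt) gives methyl hexadeca-9,12-diynoate F6. Semi-hydrogenation of F6 (H2, Pd on CaCO3 poisoned with Pb(OAc)2, quinoline, EtOAc) gives 6.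

**Further compounds**
F1 | step 5 | 1,2,4,5-tetramethoxy-3-(non-8-en-1-yl)benzene | C=CCCCCCCCc1c(OC)c(OC)cc(OC)c1OC
F2 | step 5 | 8-(2,3,5,6-tetramethoxyphenyl)octanal | O=CCCCCCCCc1c(OC)c(OC)cc(OC)c1OC
F3 | step 5 | 1,2,4,5-tetramethoxy-3-[(8Z,11Z)-pentadeca-8,11-dien-1-yl]benzene | CCC/C=C\C/C=C\CCCCCCCc1c(OC)c(OC)cc(OC)c1OC
F4 | step 6 | 2,5-dihydroxy-3-[(8Z,11Z)-pentadeca-8,11-dien-1-yl]-1,4-benzoquinone | CCC/C=C\C/C=C\CCCCCCCC1=C(O)C(=O)C=C(O)C1=O
F5 | step 3 | methyl dec-9-ynoate | COC(=O)CCCCCCCC#C
F6 | step 3 | methyl hexadeca-9,12-diynoate | CCCC#CCC#CCCCCCCCC(=O)OC
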